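Ring C of the upper (epicatechin) unit is cut at O1–C8a and C3–C4. C8a is the ring A carbon meta to both O5 and O7, so it can be an aryl fluoride open to SNAr; C3, a carbinol carbon between benzylic C4 and the O1-bearing C2, can be a dithiane acyl-anion equivalent. In one flask the O,C-dianion of an (R)-aryl(1,3-dithian-2-yl)methanol is C-benzylated by a 2-fluoro-4,6-bis(benzyloxy)benzyl bromide and its alkoxide then displaces fluoride, closing the pyran. Unmasking, cis-selective reduction, C4 oxidation and 4β→8 arylation with an epiafzelechin unit made by the same annulation, then hydrogenolysis, give the target.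

Key step: step 7

Step 1
Reactants: 1 1,3,5-trifluorobenzene
Product: 2 1,3-bis(benzyloxy)-5-fluorobenzene
Conditions: BnOH (2.1 equiv), NaH (2.1 equiv), NMP, 0 °C then 100 °C
Reagents that add atoms: benzyl alcohol, OCc1ccccc1
Why: Two successive SNAr displacements by benzyl oxide on fluorines that are meta to one another should stop at the bis-ether, because each ether group introduced slows the next substitution.

Step 2
Reactants: 2 1,3-bis(benzyloxy)-5-fluorobenzene
Product: 4 [2,4-bis(benzyloxy)-6-fluorophenyl]methanol, via aryllithium 3 (not isolated)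
Conditions: n-BuLi (1.05 equiv), THF, −78 °C; then CH2O gas (from cracked paraformaldehyde), −78 °C; H2O
Reagents that add atoms: formaldehyde, C=O
Why: Directed ortho-metalation should take place at the C–H flanked by fluorine and a benzyloxy group (the most acidic site, two equivalent positions), and the aryllithium, kept at −78 °C to avoid loss of LiF, is trapped by 1,2-addition to formaldehyde.

Step 3
Reactants: 4 [2,4-bis(benzyloxy)-6-fluorophenyl]methanol
Product: 5 2,4-bis(benzyloxy)-6-fluorobenzyl bromide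
Conditions: CBr4, PPh3, CH2Cl2, 0 °C; filtered through a short silica pad and used at once (made fresh for each of steps 7 and 13)
Reagents that add atoms: carbon tetrabromide, BrC(Br)(Br)Br
Why: The Appel reaction converts the primary benzylic alcohol into the bromide under neutral conditions that spare the electron-rich, acid-labile benzylic position.

Step 4
Reactants: 6 1,3-dithiane
Product: 7 2-lithio-1,3-dithiane (THF solution, one batch that serves steps 5 and 11)
Conditions: n-BuLi (1.0 equiv), THF, −30 °C, 2 h; solution titrated and kept at −20 °C under argon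
Reagents that add atoms: n-butyllithium, [Li]CCCC
Why: Deprotonation of the C2–H between the two sulfur atoms by n-BuLi (Corey–Seebach lithiation) should be clean, and the solution is stable at −20 °C, so one batch can be divided between the two acylations.

Step 5
Reactants: 8 methyl 3,4-bis(benzyloxy)benzoate; 7 2-lithio-1,3-dithiane (2.1 equiv)
Product: 9 [3,4-bis(benzyloxy)phenyl](1,3-dithian-2-yl)methanone
Conditions: 8 added to 7 in THF, −78 °C to 0 °C; aq. NH4Cl
Reagents that add atoms: none
Why: Acylation of 2-lithio-1,3-dithiane by the ester (Corey–Seebach chemistry) should stop at the ketone, because the acidic 2-acyl dithiane is deprotonated at once by the second equivalent of 7 and so is protected from a second addition.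

Step 6
Reactants: 9 [3,4-bis(benzyloxy)phenyl](1,3-dithian-2-yl)methanone
Product: 10 (R)-[3,4-bis(benzyloxy)phenyl](1,3-dithian-2-yl)methanol
Conditions: RuCl[(S,S)-TsDPEN](p-cymene) (1 mol %), HCO2H/Et3N (5:2), CH2Cl2, 30 °C
Reagents that add atoms: none
Why: In this Noyori–Ikariya asymmetric transfer hydrogenation the aryl group is recognised by its CH–π contact with the cymene ligand, so the (S,S) catalyst should deliver hydride to the face that gives the (R) carbinol (the spatial sense seen with α-heteroatom-substituted acetophenones), which sets the future C2.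

Step 7
Reactants: 10 (R)-[3,4-bis(benzyloxy)phenyl](1,3-dithian-2-yl)methanol; 5 2,4-bis(benzyloxy)-6-fluorobenzyl bromide
Product: 13 (2R)-5,7-bis(benzyloxy)-2-[3,4-bis(benzyloxy)phenyl]spiro[chromane-3,2'-[1,3]dithiane], via O,C-dilithio dianion 11 (not isolated), via open-chain lithium alkoxide 12 (not isolated)
Conditions: n-BuLi (2.1 equiv), THF, −78 °C to −20 °C; DMPU, then 5 (1.1 equiv), −78 °C to 0 °C; then KOt-Bu (1.2 equiv), DMF, 60 °C, same flask; H2O
Reagents that add atoms: none
Why: n-BuLi removes first the O–H and then the dithiane C–H of 10, and dianion 11 should persist because oxide is too poor a leaving group for β-elimination; its carbanion, C3 as an acyl-anion equivalent of reversed polarity, is benzylated by SN2 at the CH2 that becomes C4 (Corey–Seebach alkylation of a β-oxido dianion of the Fráter–Seebach kind), and after exchange to the potassium alkoxide in DMF the C2 oxygen adds to the fluorine-bearing C8a and fluoride leaves from the Meisenheimer adduct (intramolecular SNAr etherification, the closest known type being chroman closure of 3-(2-fluoroaryl)propan-1-olates). Ring C is the only ring closed, by a 6-exo-trig attack on the arene that is helped by the fully substituted spiro carbon. No stereocentre is created: C2 comes unchanged from 10, since its C–O bond is never broken and its C–H is not acidic next to an alkoxide, and C3 is a dithioketal carbon without stereochemistry. The step needs C- over O-benzylation, secured by the far higher nucleophilicity of the carbanion at −78 °C, and O-arylation by the C2 oxygen alone, secured by the dithioketal, which rules out the enolate O-arylation to a benzofuran and the C2 epimerisation that a free C3 ketone would allow. The fluoride is activated only inductively by the two meta ether oxygens, which is why the potassium alkoxide, DMF and warming are used.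

Step 8
Reactants: 13 (2R)-5,7-bis(benzyloxy)-2-[3,4-bis(benzyloxy)phenyl]spiro[chromane-3,2'-[1,3]dithiane]
Product: 14 (2R)-5,7-bis(benzyloxy)-2-[3,4-bis(benzyloxy)phenyl]chroman-3-one
Conditions: MeI (10 equiv), CaCO3, MeCN/H2O (9:1), 45 °C
Reagents that add atoms: water, O
Why: S-Methylation of the dithioketal and hydrolysis of the sulfonium species under CaCO3 buffering (alkylative dethioacetalisation) should unmask the C3 ketone without enolisation toward C2.

Step 9
Reactants: 14 (2R)-5,7-bis(benzyloxy)-2-[3,4-bis(benzyloxy)phenyl]chroman-3-one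
Product: 15 (2R,3R)-5,7-bis(benzyloxy)-2-[3,4-bis(benzyloxy)phenyl]chroman-3-ol (tetra-O-benzyl epicatechin)
Conditions: LiBH(s-Bu)3 (L-Selectride), LiBr, THF, −78 °C; H2O
Reagents that add atoms: none
Why: Substrate-controlled reduction by the bulky trialkylborohydride: equatorial attack on the half-chair that holds the 2-aryl group equatorial should give the axial C3 alcohol, cis to the aryl group (2R,3R), as is typical for flavan-3-ones.

Step 10
Reactants: 15 (2R,3R)-5,7-bis(benzyloxy)-2-[3,4-bis(benzyloxy)phenyl]chroman-3-ol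
Product: 16 (2R,3R,4S)-5,7-bis(benzyloxy)-2-[3,4-bis(benzyloxy)phenyl]-4-(2-hydroxyethoxy)chroman-3-ol
Conditions: DDQ (2 equiv), ethylene glycol (10 equiv), CH2Cl2, rt
Reagents that add atoms: ethylene glycol, OCCO
Why: DDQ removes hydride from benzylic C4, which is activated by the ortho and para ether oxygens of ring A, and the quinone-methide-type cation is trapped by ethylene glycol trans to the axial 3-OH, which sets C4 (benzylic oxidative etherification).

Step 11
Reactants: 17 methyl 4-(benzyloxy)benzoate; 7 2-lithio-1,3-dithiane (2.1 equiv)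
Product: 18 [4-(benzyloxy)phenyl](1,3-dithian-2-yl)methanone
Conditions: 17 added to 7 in THF, −78 °C to 0 °C; aq. NH4Cl
Reagents that add atoms: none
Why: Same Corey–Seebach acylation of 2-lithio-1,3-dithiane as in step 5, in which the acidic acyl dithiane is protected as its enolate against over-addition.

Step 12
Reactants: 18 [4-(benzyloxy)phenyl](1,3-dithian-2-yl)methanone
Product: 19 (R)-[4-(benzyloxy)phenyl](1,3-dithian-2-yl)methanol
Conditions: RuCl[(S,S)-TsDPEN](p-cymene) (1 mol %), HCO2H/Et3N (5:2), CH2Cl2, 30 °C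
Reagents that add atoms: none
Why: Same Noyori–Ikariya asymmetric transfer hydrogenation as in step 6, in which the aryl group directs hydride delivery to give the (R) carbinol that becomes C2 of the lower unit.

Step 13
Reactants: 19 (R)-[4-(benzyloxy)phenyl](1,3-dithian-2-yl)methanol; 5 2,4-bis(benzyloxy)-6-fluorobenzyl bromide
Product: 22 (2R)-5,7-bis(benzyloxy)-2-[4-(benzyloxy)phenyl]spiro[chromane-3,2'-[1,3]dithiane], via O,C-dilithio dianion 20 (not isolated), via open-chain lithium alkoxide 21 (not isolated)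
Conditions: n-BuLi (2.1 equiv), THF, −78 °C to −20 °C; DMPU, then 5 (1.1 equiv), −78 °C to 0 °C; then KOt-Bu (1.2 equiv), DMF, 60 °C, same flask; H2O
Reagents that add atoms: none
Why: Same one-flask Corey–Seebach C-benzylation and intramolecular SNAr closure as in step 7, in which C2 is carried over unchanged from 19.

Step 14
Reactants: 22 (2R)-5,7-bis(benzyloxy)-2-[4-(benzyloxy)phenyl]spiro[chromane-3,2'-[1,3]dithiane]
Product: 23 (2R)-5,7-bis(benzyloxy)-2-[4-(benzyloxy)phenyl]chroman-3-one
Conditions: MeI (10 equiv), CaCO3, MeCN/H2O (9:1), 45 °C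
Reagents that add atoms: water, O
Why: Alkylative dethioacetalisation as in step 8 should unmask the ketone under buffered conditions.

Step 15
Reactants: 23 (2R)-5,7-bis(benzyloxy)-2-[4-(benzyloxy)phenyl]chroman-3-one
Product: 24 (2R,3R)-5,7-bis(benzyloxy)-2-[4-(benzyloxy)phenyl]chroman-3-ol (tri-O-benzyl epiafzelechin)
Conditions: LiBH(s-Bu)3 (L-Selectride), LiBr, THF, −78 °C; H2O
Reagents that add atoms: none
Why: As in step 9, equatorial hydride delivery by the bulky borohydride should give the axial 3-OH cis to the 2-aryl group (2R,3R), a substrate-controlled ketone reduction.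

Step 16
Reactants: 16 (2R,3R,4S)-5,7-bis(benzyloxy)-2-[3,4-bis(benzyloxy)phenyl]-4-(2-hydroxyethoxy)chroman-3-ol; 24 (2R,3R)-5,7-bis(benzyloxy)-2-[4-(benzyloxy)phenyl]chroman-3-ol (4 equiv)
Product: 25 (2R,3R,4R)-5,7-bis(benzyloxy)-2-[3,4-bis(benzyloxy)phenyl]-4-{(2R,3R)-5,7-bis(benzyloxy)-2-[4-(benzyloxy)phenyl]-3-hydroxychroman-8-yl}chroman-3-ol
Conditions: TiCl4 (1.1 equiv), CH2Cl2/THF (9:1), 0 °C to rt; aq. NaHCO3; excess 24 recovered
Reagents that add atoms: none
Why: TiCl4 chelates and ionises the glycol ether to the C4 benzylic cation, which is attacked by C8 of 24 (the less hindered of its two nucleophilic ring A positions) from the face opposite the axial 3-OH, so the 3,4-trans (4β) bond and the C4 stereocentre should form under substrate control, while excess 24 suppresses oligomers (Friedel–Crafts-type benzylic arylation).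

Step 17
Reactants: 25 hepta-O-benzyl epicatechin-(4β→8)-epiafzelechin
Product: 26 epicatechin-(4β→8)-epiafzelechin (target)
Conditions: H2 (1 atm), Pd(OH)2/C, THF/MeOH/H2O, rt
Reagents that add atoms: none
Why: Hydrogenolysis of the seven benzyl ethers under neutral conditions should leave the acid-labile interflavan bond and all five stereocentres untouched.

Compound list
1 | 1,3,5-trifluorobenzene | Fc1cc(F)cc(F)c1 | starting material
2 | 1,3-bis(benzyloxy)-5-fluorobenzene | Fc1cc(OCc2ccccc2)cc(OCc2ccccc2)c1 | intermediate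
3 | [2,4-bis(benzyloxy)-6-fluorophenyl]lithium (not isolated) | [Li]c1c(F)cc(OCc2ccccc2)cc1OCc1ccccc1 | intermediate
4 | [2,4-bis(benzyloxy)-6-fluorophenyl]methanol | OCc1c(F)cc(OCc2ccccc2)cc1OCc1ccccc1 | intermediate
5 | 2,4-bis(benzyloxy)-6-fluorobenzyl bromide | BrCc1c(F)cc(OCc2ccccc2)cc1OCc1ccccc1 | intermediate
6 | 1,3-dithiane | C1CSCSC1 | starting material
7 | 2-lithio-1,3-dithiane (THF solution) | [Li]C1SCCCS1 | intermediate
8 | methyl 3,4-bis(benzyloxy)benzoate | COC(=O)c1ccc(OCc2ccccc2)c(OCc2ccccc2)c1 | starting material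
9 | [3,4-bis(benzyloxy)phenyl](1,3-dithian-2-yl)methanone | O=C(c1ccc(OCc2ccccc2)c(OCc2ccccc2)c1)C1SCCCS1 | intermediate
10 | (R)-[3,4-bis(benzyloxy)phenyl](1,3-dithian-2-yl)methanol | O[C@H](c1ccc(OCc2ccccc2)c(OCc2ccccc2)c1)C1SCCCS1 | intermediate
11 | dilithium O,C-dianion of 10 (not isolated) | [Li+].[Li+].[O-][C@H](c1ccc(OCc2ccccc2)c(OCc2ccccc2)c1)[C-]1SCCCS1 | intermediate
12 | lithium (R)-[3,4-bis(benzyloxy)phenyl]{2-[2,4-bis(benzyloxy)-6-fluorobenzyl]-1,3-dithian-2-yl}methanolate (not isolated) | [Li+].[O-][C@H](c1ccc(OCc2ccccc2)c(OCc2ccccc2)c1)C1(Cc2c(F)cc(OCc3ccccc3)cc2OCc2ccccc2)SCCCS1 | intermediate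
13 | (2R)-5,7-bis(benzyloxy)-2-[3,4-bis(benzyloxy)phenyl]spiro[chromane-3,2'-[1,3]dithiane] | S1CCCSC12Cc3c(OCc4ccccc4)cc(OCc4ccccc4)cc3O[C@@H]2c2ccc(OCc3ccccc3)c(OCc3ccccc3)c2 | intermediate
14 | (2R)-5,7-bis(benzyloxy)-2-[3,4-bis(benzyloxy)phenyl]chroman-3-one | O=C1Cc2c(OCc3ccccc3)cc(OCc3ccccc3)cc2O[C@@H]1c1ccc(OCc2ccccc2)c(OCc2ccccc2)c1 | intermediate
15 | (2R,3R)-5,7-bis(benzyloxy)-2-[3,4-bis(benzyloxy)phenyl]chroman-3-ol | O[C@@H]1Cc2c(OCc3ccccc3)cc(OCc3ccccc3)cc2O[C@@H]1c1ccc(OCc2ccccc2)c(OCc2ccccc2)c1 | intermediate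
16 | (2R,3R,4S)-5,7-bis(benzyloxy)-2-[3,4-bis(benzyloxy)phenyl]-4-(2-hydroxyethoxy)chroman-3-ol | OCCO[C@H]1c2c(OCc3ccccc3)cc(OCc3ccccc3)cc2O[C@H](c2ccc(OCc3ccccc3)c(OCc3ccccc3)c2)[C@@H]1O | intermediate
17 | methyl 4-(benzyloxy)benzoate | COC(=O)c1ccc(OCc2ccccc2)cc1 | starting material
18 | [4-(benzyloxy)phenyl](1,3-dithian-2-yl)methanone | O=C(c1ccc(OCc2ccccc2)cc1)C1SCCCS1 | intermediate
19 | (R)-[4-(benzyloxy)phenyl](1,3-dithian-2-yl)methanol | O[C@H](c1ccc(OCc2ccccc2)cc1)C1SCCCS1 | intermediate
20 | dilithium O,C-dianion of 19 (not isolated) | [Li+].[Li+].[O-][C@H](c1ccc(OCc2ccccc2)cc1)[C-]1SCCCS1 | intermediate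
21 | lithium (R)-[4-(benzyloxy)phenyl]{2-[2,4-bis(benzyloxy)-6-fluorobenzyl]-1,3-dithian-2-yl}methanolate (not isolated) | [Li+].[O-][C@H](c1ccc(OCc2ccccc2)cc1)C1(Cc2c(F)cc(OCc3ccccc3)cc2OCc2ccccc2)SCCCS1 | intermediate
22 | (2R)-5,7-bis(benzyloxy)-2-[4-(benzyloxy)phenyl]spiro[chromane-3,2'-[1,3]dithiane] | S1CCCSC12Cc3c(OCc4ccccc4)cc(OCc4ccccc4)cc3O[C@@H]2c2ccc(OCc3ccccc3)cc2 | intermediate
23 | (2R)-5,7-bis(benzyloxy)-2-[4-(benzyloxy)phenyl]chroman-3-one | O=C1Cc2c(OCc3ccccc3)cc(OCc3ccccc3)cc2O[C@@H]1c1ccc(OCc2ccccc2)cc1 | intermediate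
24 | (2R,3R)-5,7-bis(benzyloxy)-2-[4-(benzyloxy)phenyl]chroman-3-ol | O[C@@H]1Cc2c(OCc3ccccc3)cc(OCc3ccccc3)cc2O[C@@H]1c1ccc(OCc2ccccc2)cc1 | intermediate
25 | (2R,3R,4R)-5,7-bis(benzyloxy)-2-[3,4-bis(benzyloxy)phenyl]-4-{(2R,3R)-5,7-bis(benzyloxy)-2-[4-(benzyloxy)phenyl]-3-hydroxychroman-8-yl}chroman-3-ol | c1ccccc1COc1ccc([C@H]2Oc3c(c(OCc5ccccc5)cc(OCc5ccccc5)c3[C@H]3c4c(OCc5ccccc5)cc(OCc5ccccc5)cc4O[C@H](c4ccc(OCc5ccccc5)c(OCc5ccccc5)c4)[C@@H]3O)C[C@H]2O)cc1 | intermediate
26 | (2R,3R,4R)-2-(3,4-dihydroxyphenyl)-4-[(2R,3R)-3,5,7-trihydroxy-2-(4-hydroxyphenyl)chroman-8-yl]chromane-3,5,7-triol | Oc1ccc([C@H]2Oc3c(c(O)cc(O)c3[C@H]3c4c(O)cc(O)cc4O[C@H](c4ccc(O)c(O)c4)[C@@H]3O)C[C@H]2O)cc1 | target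

Total step count: 17. Longest linear sequence: 9 steps (steps 1, 2, 3, 7, 8, 9, 10, 16, 17).

Steps most likely to fail

Step 7 (the same operation recurs as step 13). The ring closure may stall because the fluoroarene carries two donor ether groups, and incomplete C-deprotonation next to the alkoxide would divert the bromide to O-benzylation. The fallback sets out from 10 and keeps both bond formations in one flask, but moves the ring A oxygenation after the annulation. Dianion 11 is benzylated by commercial 2,4,6-trifluorobenzyl bromide, whose ring is far more activated, to give lithium (R)-[3,4-bis(benzyloxy)phenyl][2-(2,4,6-trifluorobenzyl)-1,3-dithian-2-yl]methanolate F1. On treatment of this alkoxide by KOt-Bu in DMF it should close to (2R)-2-[3,4-bis(benzyloxy)phenyl]-5,7-difluorospiro[chromane-3,2'-[1,3]dithiane] F2. The two remaining fluorides are then displaced by benzyl oxide (BnOH, NaH, NMP, 100 °C), which comes back to the route at 13.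

Step 6 (recurs as step 12). The thioacetal sulfurs may inhibit the ruthenium catalyst, or the catalyst may discriminate poorly between the aryl and the bulky dithianyl group. The fallback sets out from 9 and replaces asymmetric catalysis by resolution. NaBH4 in MeOH gives racemic [3,4-bis(benzyloxy)phenyl](1,3-dithian-2-yl)methanol F3. Esterification by (S)-2-methoxy-2-phenylacetic acid (DCC, DMAP) and chromatographic separation of the diastereomers gives (R)-[3,4-bis(benzyloxy)phenyl](1,3-dithian-2-yl)methyl (S)-2-methoxy-2-phenylacetate F4. Hydrolysis by LiOH in THF/H2O comes back to the route at 10.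

Step 8 (recurs as step 14). S-Methylation at the hindered spiro dithioketal may be slow, and prolonged heating may epimerise C2 of the ketone through enolisation. The fallback sets out from 13 and activates sulfur by oxidation instead of alkylation. One equivalent of mCPBA in CH2Cl2 at −78 °C gives the monosulfoxide (2R)-5,7-bis(benzyloxy)-2-[3,4-bis(benzyloxy)phenyl]spiro[chromane-3,2'-[1,3]dithiane] 1'-oxide F5. Cold acid hydrolysis (HCl, THF/H2O, 0 °C) then comes back to the route at 14.

Further compounds
F1 | step 7 | lithium (R)-[3,4-bis(benzyloxy)phenyl][2-(2,4,6-trifluorobenzyl)-1,3-dithian-2-yl]methanolate | [Li+].[O-][C@H](c1ccc(OCc2ccccc2)c(OCc2ccccc2)c1)C1(Cc2c(F)cc(F)cc2F)SCCCS1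
F2 | step 7 | (2R)-2-[3,4-bis(benzyloxy)phenyl]-5,7-difluorospiro[chromane-3,2'-[1,3]dithiane] | S1CCCSC12Cc3c(F)cc(F)cc3O[C@@H]2c2ccc(OCc3ccccc3)c(OCc3ccccc3)c2
F3 | step 6 | racemic [3,4-bis(benzyloxy)phenyl](1,3-dithian-2-yl)methanol | OC(c1ccc(OCc2ccccc2)c(OCc2ccccc2)c1)C1SCCCS1
F4 | step 6 | (R)-[3,4-bis(benzyloxy)phenyl](1,3-dithian-2-yl)methyl (S)-2-methoxy-2-phenylacetate | CO[C@H](C(=O)O[C@H](c1ccc(OCc2ccccc2)c(OCc2ccccc2)c1)C1SCCCS1)c1ccccc1
F5 | step 8 | (2R)-5,7-bis(benzyloxy)-2-[3,4-bis(benzyloxy)phenyl]spiro[chromane-3,2'-[1,3]dithiane] 1'-oxide (mixture of sulfoxide diastereomers) | O=S1CCCSC12Cc3c(OCc4ccccc4)cc(OCc4ccccc4)cc3O[C@@H]2c2ccc(OCc3ccccc3)c(OCc3ccccc3)c2
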